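Compare the south run with the north-east run: they differ in substrate charge, 20 mM against 10 mM, over the same 16 mM of coupling partner.

| setting | south | north-east | grey | amber | blue | green |
|---|---|---|---|---|---|---|
| substrate | 20 mM | 10 mM | 20 mM (fed, over 6.00 h) | 20 mM | 20 mM | 20 mM |
| coupling partner | 16 mM | 16 mM | 16.0 mM | 16.0 mM (fed, over 6.00 h) | 16.0 mM | 16.0 mM |
| free catalyst | 2 mM | 2 mM | 2.0 mM | 2.0 mM | 2.0 mM | 2.0 mM |
| remark | run made earlier | run made earlier | all but substrate at the start; substrate goes in evenly over 6.00 h, the run ends at 6.0 h | all but coupling partner at the start; coupling partner goes in evenly over 6.00 h, the run ends at 6.0 h | a closed flask charged with all of it at once and left for 6.0 h | one stirred flow tank at steady state, fed with the mixture as stated, mean residence time 6.0 h |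
| time |  |  | 6.0 h | 6.0 h | 6.0 h |  |

south run (percent of the substrate charged)

| time / h | target / % | over-reaction product / % |
|---|---|---|
| 1.33 | 55.4 | 21.3 |
| 2.50 | 38.2 | 38.2 |
| 4.00 | 24.9 | 55.2 |
| 5.00 | 17.1 | 61.8 |
| 6.00 | 12.8 | 69.3 |

north-east run (percent of the substrate charged)

| time / min | target / % | over-reaction product / % |
|---|---|---|
| 6.00 | 18.5 | 0 |
| 10.0 | 28.9 | 0 |
| 20.0 | 51.1 | 3.3 |
| 40.0 | 66.4 | 12.1 |
| 80.0 | 64.8 | 25.3 |

(standard deviation of a reading: 1 percentage point)

- the stated concentrations are those of everything mixed, before any reaction; amounts are the same in each set-up
- the feed brings no volume worth counting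
- the earlier runs were made in a closed, stirred flask

- the set-up with the highest share of target in all that became target or over-reaction product, at the outlet or at the end ("none" if the first two lie within 2 percentage points) (grey / amber / blue / green / none)
- share of target in all that became target or over-reaction product, at the outlet or at the end, grey
- share of target in all that became target or over-reaction product, at the outlet or at the end, amber
- share of target in all that became target or over-reaction product, at the outlet or at the end, blue
- share of target in all that became target or over-reaction product, at the outlet or at the end, green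

Add target and over-reaction product. In the south run the sum reads 80.1% at 4.00 h and 82.1% at 6.00 h, level with the 80.0% that the partner charge allows at one partner per target, so treat partner as the limiting reagent there. The north-east run, with 1.60 equivalents of partner, reads 90.1% at 80.0 min, above the south run's mark, and there substrate is the smaller charge.

Read the first-order loss constant k of target from the south run between 2.50 h and 6.00 h: 0.312 h⁻¹, a reading with its scatter.

The south run turned over 11.5 mM h⁻¹ on average up to its first reading, faster than grey's feed of 3.33 mM h⁻¹, so my reckoning lets target form in grey as substrate arrives. Forming then lasts for a window w, the time the feed takes to deliver as much substrate as there is partner: 4.80 h. Define the survival share σ as the part of the target formed, evenly over w, that is still target at the end t_f: σ = (1 − e^(−kw))/(kw) · e^(−k(t_f − w)). For grey, σ = 35.6%.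

The forecast names amber, with grey 43%, amber 49%, blue 16% and green 35%, on this ground: “Feeding mainly shortens target's time in the flask, and amber leads.” My σ for grey lies below its figure.

The flasks give grey as best: grey 38.2%, amber 27.8%, blue 15.7%, green 32.9%.

    coupling partner + free catalyst ⇌ catalyst intermediate A (K = 5500 L mol⁻¹, k = 4000 L mol⁻¹ h⁻¹)
    substrate + catalyst intermediate A ⇌ catalyst intermediate B (K = 13.0 L mol⁻¹, k = 1800 L mol⁻¹ h⁻¹)
    catalyst intermediate B → free catalyst + target (k = 900 h⁻¹)
    target → over-reaction product (k = 0.340 h⁻¹)
    2 substrate → homo dimer (k = 22.0 L mol⁻¹ h⁻¹)

Amber holds 56.4% of the substrate charged as homo dimer at the end, against 2.80% in grey, and amber has 34.1% of the substrate charged in target and over-reaction product by 3.00 h, against 43.6% at the end. Grey ends with 0.0665% of its partner charge unbound, and its share of target stands at 38.2% against σ of 35.6%. In the neighbour flask, grey with 27 mM of partner, the window 8.10 h exceeds the feed time, so w becomes t_f and σ gives 45.2%; that flask stands at 44.2%.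

All runs are calculated with made-up constants.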